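The cyclohexane ring is cut at the bond joining the azepine methine carbon (C7a, attached to the pyrrole α-carbon C10b) to the ethyl-bearing carbon C8, which lies next to the oxygen-bearing carbon C9. Since C7a is a pyrrol-2-yl carbinyl position, a racemic ring carbinol can be ionised by a chiral Brønsted acid to a planar azafulvenium ion that a tethered ketone enol captures. This closes the six-membered ring and fixes both C7a (catalyst control) and C8 (equilibration) in one operation. The precursor is a pyrrolo[1,2-a]azepin-9-ol carrying a 2-oxopentyl chain on the adjacent pyrrole β-carbon and an acid-stable methyl ester on the remote α-carbon.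

Key step: step 6

Remarks before the steps
- Locants: bicyclic compounds use pyrrolo[1,2-a]azepine numbering (pyrrole C1–C3, N4, azepine C5–C9, C9a). Tricyclic and later compounds use azepino[3,2,1-hi]indole numbering (pyrrole C1 and C2, N3, azepine C4–C7, methine C7a, ethyl-bearing C8, oxygen-bearing C9, C10, ring-fusion carbons C10a and C10b).
- Assumption: the sense of induction of the two chiral catalysts (steps 6 and 11) is not certain in advance. The (S,S)-ligand is written as a working choice, and in each step the enantiomer that gives the configuration drawn would be used.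
- Assumption: compounds 1, 2, 4, 14 and 24 are taken as catalogue chemicals.

Step 1
Reactants: 1 methyl 4-formyl-1H-pyrrole-2-carboxylate; 2 tert-butyl 5-bromopentanoate
Product: 3 methyl 1-(5-tert-butoxy-5-oxopentyl)-4-formyl-1H-pyrrole-2-carboxylate
Conditions: K2CO3, DMF, 60 °C
Reagents that add atoms: none
Why: The NH of a pyrrole flanked by ester and formyl acceptors is acidic enough for clean carbonate-mediated N-alkylation by a primary bromide (SN2), and alkylating at the aldehyde stage avoids the competing C-alkylation that the later pyrrolylmethyl ketone would invite.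

Step 2
Reactants: 3 methyl 1-(5-tert-butoxy-5-oxopentyl)-4-formyl-1H-pyrrole-2-carboxylate; 4 1-nitrobutane
Product: 5 methyl 1-(5-tert-butoxy-5-oxopentyl)-4-[(E)-2-nitropent-1-en-1-yl]-1H-pyrrole-2-carboxylate
Conditions: NH4OAc (0.5 equiv), 4 (3 equiv), toluene, 4 Å MS, 100 °C
Reagents that add atoms: none
Why: Henry (nitroaldol) condensation with dehydration in the same flask is driven by conjugation of the nitroalkene with the pyrrole and gives the (E)-isomer, attaching the complete five-carbon side chain with the future carbonyl carbon marked by the nitro group.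

Step 3
Reactants: 5 methyl 1-(5-tert-butoxy-5-oxopentyl)-4-[(E)-2-nitropent-1-en-1-yl]-1H-pyrrole-2-carboxylate
Product: 6 methyl 1-(5-tert-butoxy-5-oxopentyl)-4-(2-oxopentyl)-1H-pyrrole-2-carboxylate
Conditions: Fe powder, AcOH/H2O (9:1), 70 °C
Reagents that add atoms: water, O
Why: Iron in aqueous acetic acid reduces the conjugated nitroalkene to the oxime or enamine level, which hydrolyses in the medium to the ketone (reductive Nef-type conversion of an aryl nitroalkene into an arylacetone), while both ester groups are inert.

Step 4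
Reactants: 6 methyl 1-(5-tert-butoxy-5-oxopentyl)-4-(2-oxopentyl)-1H-pyrrole-2-carboxylate
Product: 9 methyl 9-oxo-1-(2-oxopentyl)-6,7,8,9-tetrahydro-5H-pyrrolo[1,2-a]azepine-3-carboxylate, via carboxylic acid 7 (not isolated), via mixed anhydride 8 (not isolated)
Conditions: TFA, CH2Cl2, rt; concentrate; (CF3CO)2O, CH2Cl2 (0.01 M), 0 °C → rt
Reagents that add atoms: none
Why: Acidolysis frees the chain carboxylic acid, whose trifluoroacetic mixed anhydride acylates C5, the only open pyrrole α-position the tether can reach (intramolecular Friedel–Crafts acylation closing the seven-membered ketone), and the acid-stable methyl ester and the side-chain ketone pass through unchanged.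

Step 5
Reactants: 9 methyl 9-oxo-1-(2-oxopentyl)-6,7,8,9-tetrahydro-5H-pyrrolo[1,2-a]azepine-3-carboxylate
Product: 11 methyl 9-hydroxy-1-(2-oxopentyl)-6,7,8,9-tetrahydro-5H-pyrrolo[1,2-a]azepine-3-carboxylate (racemic), via lithium enolate 10 (not isolated)
Conditions: LiN(SiMe3)2 (1.05 equiv), THF, −78 °C; i-Bu2AlH (1.2 equiv), −78 °C; aq. NH4Cl, aq. potassium sodium tartrate
Reagents that add atoms: none
Why: A plain hydride reduction would attack the more electrophilic side-chain ketone first, so this ketone, by far the more acidic one, is converted into its pyrrole-conjugated lithium enolate, which is inert to hydride, and i-Bu2AlH then reduces only the 2-acylpyrrole ketone before aqueous work-up returns the side-chain ketone (in-situ protection of a ketone as its enolate), with no stereocontrol needed because the carbinol is used as the racemate.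

Step 6
Reactants: 11 methyl 9-hydroxy-1-(2-oxopentyl)-6,7,8,9-tetrahydro-5H-pyrrolo[1,2-a]azepine-3-carboxylate (racemic)
Product: 13 methyl (7aR,8R)-8-ethyl-9-oxo-4,5,6,7,7a,8,9,10-octahydroazepino[3,2,1-hi]indole-2-carboxylate, via azafulvenium ion 12 (not isolated)
Conditions: 3,3'-bis(2,4,6-triisopropylphenyl)-1,1'-binaphthyl-2,2'-diyl N-(trifluoromethylsulfonyl)phosphoramide (10 mol %) of the handedness required for (7aR,8R)-13, toluene (0.02 M), 5 Å MS, 0 °C → rt
Reagents that add atoms: none
Why: The strong chiral acid protonates the C9 hydroxyl of either enantiomer of 11 and water departs to give the same planar 1-azafulvenium ion 12 (charge delocalised from C9 over C9a to the ring nitrogen) as a contact ion pair with the chiral phosphoramidate, which makes the step enantioconvergent. The side-chain ketone enolises under the same acid and the propyl-side enol carbon adds to C9, forming the C7a–C8 bond of 13 and the cyclohexanone in a 6-(enolendo)-endo-trig closure, since both the enol C=C and the exocyclic C9=C9a bond of the cation lie inside the new ring. The closest known reaction type is the chiral phosphoric acid-catalysed, enantioconvergent SN1-type substitution of indolyl and pyrrolyl carbinols by enols and enamides, used here intramolecularly on an N-alkylpyrrole. The C7a configuration is set by the counter-anion, which shields one face of the cation and hydrogen-bonds the enol OH, whereas the C8 ethyl centre is α to the new ketone and should settle under the acid in the trans, diequatorial arrangement. The step needs capture by the propyl-side enol, which is secured because the more stable pyrrole-conjugated enol could only close a four-membered ring and simply reverts. It also needs a cation that resists side reactions, which is secured by the C3 methyl ester (it blocks the second pyrrole α-position, damps intermolecular alkylation and is stable to the acid), by the sieves that remove water, and by reprotonation of any 8,9-alkene formed by proton loss.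

Step 7
Reactants: 13 methyl (7aR,8R)-8-ethyl-9-oxo-4,5,6,7,7a,8,9,10-octahydroazepino[3,2,1-hi]indole-2-carboxylate; 14 ethyl (2S)-2-{[(trifluoromethyl)sulfonyl]oxy}propanoate
Product: 17 methyl (7aR,8R,10S)-10-[(2S)-1-ethoxy-1-oxopropan-2-yl]-8-ethyl-9-oxo-4,5,6,7,7a,8,9,10-octahydroazepino[3,2,1-hi]indole-2-carboxylate, via lithium enolate 15 (not isolated), via C10 epimer 16 (not isolated)
Conditions: LiN(SiMe3)2, THF, −78 °C; 14, −78 → −30 °C; aq. NH4Cl; then DBU (0.2 equiv), CH2Cl2, rt
Reagents that add atoms: none
Why: Deprotonation occurs at C10, the less hindered and pyrrole-conjugated α-position, and the enolate displaces triflate from the lactate carbon with inversion (SN2 enolate alkylation with an α-triflyloxy ester), so the (S)-triflate gives the required (S)-propanoate centre, while catalytic DBU then epimerises the doubly activated C10–H to the thermodynamic isomer with the new substituent equatorial and cis to the C8 ethyl group.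

Step 8
Reactants: 17 methyl (7aR,8R,10S)-10-[(2S)-1-ethoxy-1-oxopropan-2-yl]-8-ethyl-9-oxo-4,5,6,7,7a,8,9,10-octahydroazepino[3,2,1-hi]indole-2-carboxylate
Product: 19 lactone ester (cis-fused γ-lactone O–C9/C10–CH(CH3)–C=O on the (7aR,8R,9R,10S) core; lactone α-carbon S; CO2Me at C2), via hydroxy ester 18 (not isolated)
Conditions: LiBH(s-Bu)3, THF, −78 °C; AcOH; then PPTS (10 mol %), toluene, 60 °C
Reagents that add atoms: none
Why: The bulky hydride approaches the C9 carbonyl along the equatorial trajectory, away from the axial C7a–H, to give the axial alcohol cis to both flanking equatorial substituents (as with cis-2,6-dialkylcyclohexanones), and this cis γ-hydroxy ester closes under mild acid to the cis-fused lactone without exposing the base-labile lactone α-centre (bulky-hydride ketone reduction followed by acid-catalysed lactonisation).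

Step 9
Reactants: 19 lactone ester
Product: 21 lactone acid (19 with CO2H at C2), via dilithium dicarboxylate 20 (not isolated)
Conditions: LiOH, THF/MeOH/H2O, 0 → 55 °C; then 1 M HCl to pH 2, EtOAc, rt
Reagents that add atoms: lithium hydroxide, [Li+].[OH-]
Why: Saponification (BAc2 ester hydrolysis) first opens the lactone, whose α-centre is no longer acidic as the carboxylate, and then cleaves the hindered pyrrole methyl ester, and acidification recloses the cis γ-hydroxy acid to the lactone while leaving the pyrrole-2-carboxylic acid for the next step.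

Step 10
Reactants: 21 lactone acid
Product: 23 lactone aldehyde (21 with CHO in place of CO2H at C2), via 2-unsubstituted pyrrole 22 (not isolated)
Conditions: TFA, rt; then HC(OEt)3, 0 °C; aq. NaHCO3
Reagents that add atoms: triethyl orthoformate, CCOC(OCC)OCC; water, O
Why: Electron-rich pyrrole-2-carboxylic acids lose CO2 after ipso-protonation in TFA, and the pyrrole so released is formylated in the same flask by the dialkoxycarbenium ion from the orthoformate at C2, its only free α-position (protodecarboxylation followed by orthoformate formylation).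

Step 11
Reactants: 23 lactone aldehyde; 24 ethyl 2-(bromomethyl)acrylate
Product: 26 α-methylene bis-lactone (C2 carries a (2S)-4-methylidene-5-oxooxolan-2-yl ring), via silyl ether 25 (not isolated)
Conditions: CrCl2 (10 mol %), 3,6-diphenyl-1,8-bis[(S)-4-isopropyl-4,5-dihydrooxazol-2-yl]-9H-carbazole (12 mol %), Mn powder, Me3SiCl, i-Pr2NEt (30 mol %), THF, rt; then Bu4NF, THF, 0 °C; aq. NH4Cl
Reagents that add atoms: none
Why: A chiral bis(oxazoline)–chromium allyl species adds to the aldehyde through a closed six-membered transition state (catalytic asymmetric Nozaki–Hiyama–Kishi 2-(alkoxycarbonyl)allylation), the ligand directing Si-face attack to set the (S)-carbinol centre irrespective of the remote stereocentres, and fluoride-induced desilylation gives an alkoxide that closes onto the acrylate ester under non-acidic conditions that avoid ionisation of the pyrrolyl C–O bond.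

Step 12
Reactants: 26 α-methylene bis-lactone
Product: 27 bisdehydroneotuberostemonine
Conditions: H2 (1 atm), RhCl(PPh3)3 (5 mol %), toluene/EtOH (1:1), rt
Reagents that add atoms: none
Why: Homogeneous rhodium-catalysed hydrogenation of the exocyclic 1,1-disubstituted alkene delivers H2 to the lactone face opposite the pyrrolyl group on the γ-carbon, giving the cis-α-methyl-γ-substituted lactone with the (S)-methyl centre, and unlike palladium on carbon it should not hydrogenolyse the pyrrolylic C–O bond.

Compound list
1 | methyl 4-formyl-1H-pyrrole-2-carboxylate | COC(=O)c1cc(C=O)c[nH]1 | starting material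
2 | tert-butyl 5-bromopentanoate | CC(C)(C)OC(=O)CCCCBr | starting material
3 | methyl 1-(5-tert-butoxy-5-oxopentyl)-4-formyl-1H-pyrrole-2-carboxylate | COC(=O)c1cc(C=O)cn1CCCCC(=O)OC(C)(C)C | intermediate
4 | 1-nitrobutane | CCCC[N+](=O)[O-] | starting material
5 | methyl 1-(5-tert-butoxy-5-oxopentyl)-4-[(E)-2-nitropent-1-en-1-yl]-1H-pyrrole-2-carboxylate | CCC/C(=C\c1cn(CCCCC(=O)OC(C)(C)C)c(C(=O)OC)c1)[N+](=O)[O-] | intermediate
6 | methyl 1-(5-tert-butoxy-5-oxopentyl)-4-(2-oxopentyl)-1H-pyrrole-2-carboxylate | CCCC(=O)Cc1cn(CCCCC(=O)OC(C)(C)C)c(C(=O)OC)c1 | intermediate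
7 | 5-[2-(methoxycarbonyl)-4-(2-oxopentyl)-1H-pyrrol-1-yl]pentanoic acid | CCCC(=O)Cc1cn(CCCCC(=O)O)c(C(=O)OC)c1 | intermediate (not isolated)
8 | 5-[2-(methoxycarbonyl)-4-(2-oxopentyl)-1H-pyrrol-1-yl]pentanoic trifluoroacetic anhydride | CCCC(=O)Cc1cn(CCCCC(=O)OC(=O)C(F)(F)F)c(C(=O)OC)c1 | intermediate (not isolated)
9 | methyl 9-oxo-1-(2-oxopentyl)-6,7,8,9-tetrahydro-5H-pyrrolo[1,2-a]azepine-3-carboxylate | CCCC(=O)Cc1cc(C(=O)OC)n2CCCCC(=O)c12 | intermediate
10 | lithium enolate of the side-chain ketone of 9 (pyrrole-conjugated) | CCCC([O-])=Cc1cc(C(=O)OC)n2CCCCC(=O)c12.[Li+] | intermediate (not isolated)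
11 | methyl 9-hydroxy-1-(2-oxopentyl)-6,7,8,9-tetrahydro-5H-pyrrolo[1,2-a]azepine-3-carboxylate, racemic | CCCC(=O)Cc1cc(C(=O)OC)n2CCCCC(O)c12 | intermediate (precursor of the key step)
12 | 1-azafulvenium ion from 11 (cation shown; counter-ion is the chiral phosphoramidate) | CCCC(=O)CC1=CC(C(=O)OC)=[N+]2CCCCC=C12 | intermediate (not isolated)
13 | methyl (7aR,8R)-8-ethyl-9-oxo-4,5,6,7,7a,8,9,10-octahydroazepino[3,2,1-hi]indole-2-carboxylate | CC[C@H]1C(=O)Cc2cc(C(=O)OC)n3c2[C@@H]1CCCC3 | intermediate (product of the key step)
14 | ethyl (2S)-2-{[(trifluoromethyl)sulfonyl]oxy}propanoate | CCOC(=O)[C@H](C)OS(=O)(=O)C(F)(F)F | starting material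
15 | lithium C9–C10 enolate of 13 | CC[C@H]1C([O-])=Cc2cc(C(=O)OC)n3c2[C@@H]1CCCC3.[Li+] | intermediate (not isolated)
16 | methyl (7aR,8R,10R)-10-[(2S)-1-ethoxy-1-oxopropan-2-yl]-8-ethyl-9-oxo-4,5,6,7,7a,8,9,10-octahydroazepino[3,2,1-hi]indole-2-carboxylate (C10 epimer of 17) | CC[C@H]1C(=O)[C@H]([C@H](C)C(=O)OCC)c2cc(C(=O)OC)n3c2[C@@H]1CCCC3 | intermediate (not isolated)
17 | methyl (7aR,8R,10S)-10-[(2S)-1-ethoxy-1-oxopropan-2-yl]-8-ethyl-9-oxo-4,5,6,7,7a,8,9,10-octahydroazepino[3,2,1-hi]indole-2-carboxylate | CC[C@H]1C(=O)[C@@H]([C@H](C)C(=O)OCC)c2cc(C(=O)OC)n3c2[C@@H]1CCCC3 | intermediate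
18 | methyl (7aR,8R,9R,10S)-10-[(2S)-1-ethoxy-1-oxopropan-2-yl]-8-ethyl-9-hydroxy-4,5,6,7,7a,8,9,10-octahydroazepino[3,2,1-hi]indole-2-carboxylate (8-ethyl, 9-OH and 10-substituent all cis) | CC[C@H]1[C@@H](O)[C@@H]([C@H](C)C(=O)OCC)c2cc(C(=O)OC)n3c2[C@@H]1CCCC3 | intermediate (not isolated)
19 | lactone ester: cis-fused γ-lactone O–C9/C10–CH(CH3)–C(=O) on the (7aR,8R,9R,10S) core, lactone α-carbon (S) with methyl on the concave face, CO2Me at C2 | CC[C@H]1[C@H]2OC(=O)[C@@H](C)[C@H]2c2cc(C(=O)OC)n3c2[C@@H]1CCCC3 | intermediate
20 | dilithium salt of the ring-opened hydroxy diacid from 19 | CC[C@H]1[C@@H](O)[C@@H]([C@H](C)C(=O)[O-])c2cc(C(=O)[O-])n3c2[C@@H]1CCCC3.[Li+].[Li+] | intermediate (not isolated)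
21 | lactone acid: 19 with CO2H at C2 | CC[C@H]1[C@H]2OC(=O)[C@@H](C)[C@H]2c2cc(C(=O)O)n3c2[C@@H]1CCCC3 | intermediate
22 | 2-unsubstituted pyrrole lactone: 21 after loss of CO2 | CC[C@H]1[C@H]2OC(=O)[C@@H](C)[C@H]2c2ccn3c2[C@@H]1CCCC3 | intermediate (not isolated)
23 | lactone aldehyde: CHO at C2 | CC[C@H]1[C@H]2OC(=O)[C@@H](C)[C@H]2c2cc(C=O)n3c2[C@@H]1CCCC3 | intermediate
24 | ethyl 2-(bromomethyl)acrylate | C=C(CBr)C(=O)OCC | starting material
25 | trimethylsilyl ether of the (S)-homoallylic alcohol: C2 bears CH(OSiMe3)CH2C(=CH2)CO2Et | CC[C@H]1[C@H]2OC(=O)[C@@H](C)[C@H]2c2cc([C@H](CC(=C)C(=O)OCC)O[Si](C)(C)C)n3c2[C@@H]1CCCC3 | intermediate (not isolated)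
26 | α-methylene bis-lactone: C2 bears a (2S)-4-methylidene-5-oxooxolan-2-yl ring | CC[C@H]1[C@H]2OC(=O)[C@@H](C)[C@H]2c2cc([C@@H]3CC(=C)C(=O)O3)n3c2[C@@H]1CCCC3 | intermediate
27 | bisdehydroneotuberostemonine: C2 bears a (2S,4S)-4-methyl-5-oxooxolan-2-yl ring (cis); core (7aR,8R,9R,10S), fused-lactone α-carbon (S) | CC[C@H]1[C@H]2OC(=O)[C@@H](C)[C@H]2c2cc([C@@H]3C[C@H](C)C(=O)O3)n3c2[C@@H]1CCCC3 | target

Total step count: 12. Longest linear sequence: 12 steps (1 → 27); all other carbon inputs are purchased.

Steps most likely to fail

1. Step 6. The ion pair of the N-alkyl azafulvenium ion has no N–H anchor for the anion, so facial discrimination may be poor, or the cation may be diverted into proton loss and intermolecular alkylation before the enol closes the ring. The fallback sets out from 9 and returns at 13. Diketone 9 is cyclised by acid-catalysed intramolecular aldol condensation (TsOH, toluene, reflux, water removal), in which the O-protonated 2-acylpyrrole is the electrophile and the propyl-side enol the nucleophile, to the tricyclic enone F1. Hydrogenation of the C7a=C8 bond (H2, Pd/C, EtOAc) and equilibration of the ethyl centre with DBU should give the racemic trans ketone F2. Resolution by preparative chromatography on a chiral stationary phase then gives 13.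

2. Step 7. Displacement at the secondary triflate by the hindered, stabilised enolate may be slow, so that elimination to the acrylate, O-alkylation or erosion of configuration at the lactate carbon competes. The fallback sets out from 13 and returns at 19. Enolate 15 is alkylated with the primary electrophile ethyl bromoacetate and equilibrated with DBU to the keto ester F3. Reduction with LiBH(s-Bu)3 gives the hydroxy ester F4, which closes with PPTS to the unsubstituted cis-lactone F5. Its lithium enolate F6 (LiN(i-Pr)2, THF, −78 °C) is methylated with MeI on the convex face to the α-epimeric methyl lactone F7. Deprotonation to the lithium enolate F8 and kinetic protonation on the convex face with 2,6-di-tert-butyl-4-methylphenol at −78 °C then places the methyl group on the concave face and gives 19.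

3. Step 11. The electron-rich pyrrole-2-carbaldehyde may react sluggishly with the allylchromium species, catalyst control of the new carbinol centre may be incomplete, or the pyrrolyl C–O bond may ionise during lactone closure with loss of configuration. The fallback sets out from 22 (isolated by omitting the orthoformate in step 10) and returns at 27. (S)-4-Methoxy-3-methyl-4-oxobutanoic acid (a catalogue half-ester carrying the future lactone methyl centre, COC(=O)[C@@H](C)CC(=O)O) is converted with (COCl)2 into the acid chloride F9. This acylates 22 at C2 (Friedel–Crafts acylation, CH2Cl2, 40 °C) to the keto ester F10. Corey–Bakshi–Shibata reduction with the (R)-oxazaborolidine and catecholborane should give the (S)-hydroxy ester F11, which lactonises with catalytic DBU directly to 27, so that steps 11 and 12 are replaced.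

Further compounds
F1 | step 6 | methyl 8-ethyl-9-oxo-4,5,6,7,9,10-hexahydroazepino[3,2,1-hi]indole-2-carboxylate (C7a=C8 enone) | CCC1=C2CCCCn3c(C(=O)OC)cc(c23)CC1=O
F2 | step 6 | racemic trans ketone (13 together with its enantiomer) | CC[C@H]1C(=O)Cc2cc(C(=O)OC)n3c2[C@@H]1CCCC3.CC[C@@H]1C(=O)Cc2cc(C(=O)OC)n3c2[C@H]1CCCC3
F3 | step 7 | methyl (7aR,8R,10S)-10-(2-ethoxy-2-oxoethyl)-8-ethyl-9-oxo-4,5,6,7,7a,8,9,10-octahydroazepino[3,2,1-hi]indole-2-carboxylate | CC[C@H]1C(=O)[C@@H](CC(=O)OCC)c2cc(C(=O)OC)n3c2[C@@H]1CCCC3
F4 | step 7 | all-cis hydroxy ester from F3 (9-OH cis to 8-ethyl and to the 10-substituent) | CC[C@H]1[C@@H](O)[C@@H](CC(=O)OCC)c2cc(C(=O)OC)n3c2[C@@H]1CCCC3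
F5 | step 7 | unsubstituted cis-fused lactone ester (19 without the lactone methyl group) | CC[C@H]1[C@H]2OC(=O)C[C@H]2c2cc(C(=O)OC)n3c2[C@@H]1CCCC3
F6 | step 7 | lithium enolate of lactone F5 | CC[C@H]1[C@H]2OC([O-])=C[C@H]2c2cc(C(=O)OC)n3c2[C@@H]1CCCC3.[Li+]
F7 | step 7 | lactone α-epimer of 19 (methyl on the convex face) | CC[C@H]1[C@H]2OC(=O)[C@H](C)[C@H]2c2cc(C(=O)OC)n3c2[C@@H]1CCCC3
F8 | step 7 | lithium enolate of lactone F7 | CC[C@H]1[C@H]2OC([O-])=C(C)[C@H]2c2cc(C(=O)OC)n3c2[C@@H]1CCCC3.[Li+]
F9 | step 11 | methyl (2S)-4-chloro-2-methyl-4-oxobutanoate | COC(=O)[C@@H](C)CC(=O)Cl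
F10 | step 11 | keto ester: C2 of 22 acylated, bearing C(=O)CH2CH(CH3)CO2Me with (S)-methyl centre | CC[C@H]1[C@H]2OC(=O)[C@@H](C)[C@H]2c2cc(C(=O)C[C@H](C)C(=O)OC)n3c2[C@@H]1CCCC3
F11 | step 11 | (S)-hydroxy ester from F10: C2 bears CH(OH)CH2CH(CH3)CO2Me | CC[C@H]1[C@H]2OC(=O)[C@@H](C)[C@H]2c2cc([C@@H](O)C[C@H](C)C(=O)OC)n3c2[C@@H]1CCCC3
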